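**Remarks on the chemistry**

- The acetal carbon made in step 19 forms as both epimers. It is written without a stereodescriptor in 30, 32 and 33 because it becomes the C12 carbonyl in step 21.
- 3-[(4-Methoxybenzyl)oxy]propanoic acid (9) is taken as a catalogue compound.
- Abbreviations: TES = triethylsilyl, TBS = tert-butyldimethylsilyl, TBDPS = tert-butyldiphenylsilyl, PMB = 4-methoxybenzyl, 9-BBN = 9-borabicyclo[3.3.1]nonane, DDQ = 2,3-dichloro-5,6-dicyano-1,4-benzoquinone, TEMPO = 2,2,6,6-tetramethylpiperidin-1-oxyl.

## Analysis of the target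

Target 48 is a germacrane-derived sesquiterpenoid lactone in which an ether oxygen links C5 to C10 of the ten-membered carbocycle. Atom numbering: ring A is the oxepane O–C5–C4–C3–C2–C1–C10, ring B the oxepane O–C5–C6–C7–C8–C9–C10 and ring C the lactone O–C6–C7–C11–C12; C13 is the exocyclic methylene carbon, C14 the methyl group on C10 and C15 the acetoxymethyl carbon on C4. There are seven stereocentres (3R,4R,5R,6R,7R,8R,10R). On ring B the hydrogens on C5, C6, C7 and C8 share one face, so O6, C11 and O8 are mutually cis (cis-fused lactone, C8 ester cis to C11). On ring A the C3 hydroxyl and C15 are cis to each other and trans to C6, and the C5–C6 and C10–C9 bonds leave ring A on opposite faces, so ring B spans a trans-2,7-disubstituted oxepane, the inside–outside arrangement of bicyclo[4.4.1] systems known from the ingenanes. C10 is a fully substituted ether carbon that cannot be corrected once it is set. The sensitive groups are the exocyclic methylene lactone (a base-labile Michael acceptor), the (Z)-2-(acetoxymethyl)but-2-enoate on O8 (prone to Z-to-E isomerisation and to allylic substitution), two primary acetates beside a free secondary C3 hydroxyl, and a C8 oxygen that can translactonise when it is free and cis to C11. The synthesis is hard because of the strained trans-bridged bicycle with its tertiary ether and the contiguous C5–C6–C7–C8 array. The plan rests on one feature: C6–O, C7–C11 and C8–O lie on three neighbouring carbons of ring B, so a two-carbon radical held as an acetal on O6 can reach only C7 of a C7=C8 double bond, which closes ring C and leaves a radical on C8 that can be oxygenated.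

## Retrosynthetic reasoning

**Acetates and C8 ester.** The two primary acetates of 48 are removed first, giving triol 47, because primary hydroxyls can be acetylated selectively beside the hindered C3 hydroxyl at the very end. Triol 47 comes from the tris-silyl ether 46. In 46 the C8–O(acyl) bond is cut so that C8 is the electrophile and acid 45 the nucleophile. This leads to alcohol 38, whose O8 is trans to C11, and asks the forward esterification to invert C8. Cutting here keeps the isomerisable Z-enoate out of every basic step.

**Lactone functionality.** Alcohol 38 is traced to alkoxyamine 37 (N–O cleavage), 37 to lactone 34 (removal of C13) and 34 to the lactol ether 32 (C12 taken down one oxidation level). Keeping O8 as an alkoxyamine through these steps means it can neither translactonise nor add to the methylene lactone. The forward steps must oxidise an acetal and methylenate an enolate without disturbing that group.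

**Key disconnection.** In 32 the C7–C11 bond and the C8–O bond are cut together, which opens ring C and gives the bromoacetal 30 and the nitroxide 31. This is the only cut that uses the O6/C7/C8 adjacency. It replaces an aldol-type lactone annulation on a strained seven-membered ring by an intramolecular radical addition whose regiochemistry and C6/C7 relationship are fixed by the tether. The forward step must cyclise before the nitroxide intercepts the first radical.

**Acetal tether.** The acetal C–O6 bond of 30 is cut to the bicyclic allylic alcohol 28 and ethyl vinyl ether 29. The acetal carries C11 and C12 at the right oxidation level and avoids the poor cyclisation geometry of an ester tether.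

**Ring B.** The C7=C8 double bond of 28 is cut to the diene 27 (vinyl on C6, allyl on C10). Metathesis is chosen because it is reversible up to the ring-closing event and has closed inside–outside bicyclo[4.4.1]undecenes before, and because it places the alkene exactly where the radical step needs it.

**C6 vinyl carbinol.** The vinyl group of 27 is traced through the terminal epoxide 26 to the diol 24. In the forward direction a C6/C7 diol is converted to an allylic alcohol with one added carbon and C6 untouched.

**Ring A.** The O–C5 bond of 24 is cut to the cis-epoxy alcohol 23. An epoxide is the one electrophile that a hindered tertiary hydroxyl will open stereospecifically, so C5 is set by inversion and C6 by retention. Epoxide 23 goes back to the Z-allylic alcohol 22, the Z-enoate 21 and the aldehyde 20. A cis-epoxide is required because O5 and O6 are syn in the target.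

**C3–C4 bond.** Aldehyde 20 is traced through 19 and 18 to triol 16 and the aldol adduct 14, which is cut at C3–C4 into imide 12 and aldehyde 8. Taking the imide carbonyl as C15 and the alkoxymethyl carbon as C5 makes the required C3/C4 relationship a syn aldol, the most reliable auxiliary-controlled version.

**Chiral pool and auxiliary.** Aldehyde 8 is traced through 6, 5, 4 and 2 to (R)-linalool 1. Linalool supplies C10 with its methyl group in the correct configuration, its trisubstituted alkene gives C1–C3 and its vinyl group is homologated to the allyl group (C9, C8). Imide 12 comes from acid 9 and oxazolidinone 10.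

**Side chain.** Acid 45 is traced through 43, 42 and 41 to but-2-enal 39. A vinyl bromide is used because halogen–metal exchange and carboxylation keep the alkene geometry, which puts the carboxyl group cis to the methyl group.

## Alternatives that were turned down

**Alternative 1:** The O–C10 and C9–C10 bonds are cut, so the tertiary ether is assembled from keto ester A1 (C14, C10, C1–C3), the C5 silyl ether A2 of a divinyl diol, and allylsilane A3. In the forward step a silyl triflate condenses A1 with A2 to an oxocarbenium ion that A3 attacks, giving the acyclic ether A4; no ring closes.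
- For it: three cheap fragments make the hindered tertiary ether in one operation, whereas the chosen route reaches that ether only in step 15 by an etherification that is itself uncertain. C5 and C6 arrive secure from a C2-symmetric diol. On ether construction this alternative is stronger.
- Against it: C10 is formed in an acyclic oxocarbenium ion whose two carbon substituents (methyl and a 2-carboxyethyl chain) differ little and whose only control element is the remote C5 centre. A mixture at the one stereocentre that cannot be repaired must be expected. A4 still lacks C3–OH and the C15 oxygen; ring A would have to be closed by C3–C4 bond formation between an ester and a vinyl group with two new stereocentres; three terminal alkenes compete in the later metathesis.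
- In its place the chosen route offers C10 taken with certainty from 1 and a key step that closes a ring and sets two stereocentres.

**Alternative 2:** The C6–C7 bond and the lactone C12–O bond are cut, which leads to the aldehyde A5 carrying a 2-(bromomethyl)acrylate. In the forward step divalent chromium turns the allylic bromide into an allylchromium species whose C7 adds to the C6 aldehyde, closing ring B; the alkoxide then lactonises to A6.
- For it: ring B, ring C and the exocyclic methylene arrive together, and O8 is already in place with its final configuration. The acetal oxidation, the methylenation and the inversion at C8 of the chosen route (steps 21, 22 and 28) are not needed. In the endgame this alternative is shorter and stronger.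
- Against it: ring B would be closed by a carbonyl addition across the trans-2,7-disubstituted oxepane through a cyclic transition state that must absorb the strain of the inside–outside bicycle. C6 and C7 would be decided by conformational preference, not by a geometric constraint. A5 needs a separately made C8 stereocentre next to the acrylate and an epimerisable aldehyde on C5, so it is longer to reach than 27.
- In its place the chosen route separates the two tasks: metathesis closes the strained ring, and the O6 tether enforces the cis C6/C7 relationship.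

**Alternative 3:** The C7–C8 and O8–C6 bonds are cut, which leads to the 2-furyl oxepane aldehyde A7. In the forward step irradiation brings the C8 aldehyde onto the substituted double bond of the furan (Paternò–Büchi reaction), closing ring B and an oxetane in A8.
- For it: the step needs no reagent, the furan brings C6, C7, C11, C12 and the lactone oxygen as one unit, and C7–C8 is formed directly. It is more convergent than the chosen route.
- Against it: the cycloaddition must take place on the more hindered C2=C3 bond of a 2-alkylfuran, with regiochemistry imposed by a short tether across the trans-disubstituted oxepane. In A8, C6 is a ketal carbon, so the C6 stereocentre must be re-created by a reductive opening. The enol ether must still be oxidised to the lactone and C13 added, all on an acid-sensitive bis-acetal.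
- In its place the chosen route carries C6 intact from step 14 and uses it to direct C7.

Key step: step 20

## Route

Step 1
Reactants: 1 (R)-linalool
Product: 2 (R)-3,7-dimethyl-3-(triethylsilyloxy)octa-1,6-diene
Conditions: Et3SiOTf, 2,6-lutidine, CH2Cl2, −78 → 0 °C
Reagents that add atoms: triethylsilyl trifluoromethanesulfonate, CC[Si](CC)(CC)OS(=O)(=O)C(F)(F)F
Why: Silyl triflate silylation of a tertiary alcohol; the C10 stereocentre with its methyl C14 is carried over unchanged from the chiral pool, and the ether keeps the hydroxyl out of the borane, ylide and boron enolate steps that follow.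

Step 2
Reactants: 2 (R)-3,7-dimethyl-3-(triethylsilyloxy)octa-1,6-diene
Product: 4 (R)-3,7-dimethyl-3-(triethylsilyloxy)oct-6-en-1-ol, via B-alkyl-9-borabicyclononane adduct 3 (not isolated)
Conditions: 9-BBN, THF, 0 °C → rt; then NaOH, H2O2, H2O, 0 °C
Reagents that add atoms: hydrogen peroxide, OO
Why: Brown hydroboration–oxidation; 9-BBN adds anti-Markovnikov to the monosubstituted vinyl group much faster than to the trisubstituted alkene, so the vinyl carbons become C9 and C8 with oxygen on C8.

Step 3
Reactants: 4 (R)-3,7-dimethyl-3-(triethylsilyloxy)oct-6-en-1-ol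
Product: 5 (R)-3,7-dimethyl-3-(triethylsilyloxy)oct-6-enal
Conditions: Dess–Martin periodinane, NaHCO3, CH2Cl2, 0 °C → rt
Reagents that add atoms: none
Why: Dess–Martin oxidation under buffered, non-basic conditions stops at the aldehyde and does not eliminate the β-silyloxy group.

Step 4
Reactants: 5 (R)-3,7-dimethyl-3-(triethylsilyloxy)oct-6-enal
Product: 6 (R)-4,8-dimethyl-4-(triethylsilyloxy)nona-1,7-diene
Conditions: Ph3PCH3Br, KN(SiMe3)2, THF, 0 °C; then 5, −78 °C → rt
Reagents that add atoms: methyltriphenylphosphonium bromide, C[P+](c1ccccc1)(c1ccccc1)c1ccccc1.[Br-]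
Why: Wittig methylenation turns the C8 aldehyde into the allyl group on C10 that the ring-closing metathesis needs; the salt-free ylide at low temperature adds faster than it deprotonates the aldehyde.

Step 5
Reactants: 6 (R)-4,8-dimethyl-4-(triethylsilyloxy)nona-1,7-diene
Product: 8 (R)-4-methyl-4-(triethylsilyloxy)hept-6-enal, via secondary ozonide 7 (not isolated)
Conditions: O3, CH2Cl2, −78 °C (Sudan red 7B as end-point indicator); then PPh3, −78 °C → rt
Reagents that add atoms: ozone, [O-][O+]=O
Why: Ozonolysis with reductive work-up; the electron-rich trisubstituted alkene is consumed well before the monosubstituted allyl alkene when ozone is dosed to the dye end point, which uncovers C3 as an aldehyde and leaves C1 and C2 as the chain.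

Step 6
Reactants: 9 3-[(4-methoxybenzyl)oxy]propanoic acid; 10 (S)-4-benzyl-2-oxazolidinone
Product: 12 (S)-4-benzyl-3-{3-[(4-methoxybenzyl)oxy]propanoyl}oxazolidin-2-one, via mixed pivalic anhydride 11 (not isolated)
Conditions: t-BuCOCl, Et3N, THF, −20 °C; then 10, LiCl, −20 °C → rt
Reagents that add atoms: none
Why: N-Acylation of the oxazolidinone through the mixed pivalic anhydride; the hindered pivaloyl carbonyl is not attacked, so only the 3-alkoxypropanoyl group is transferred.

Step 7
Reactants: 12 (S)-4-benzyl-3-{3-[(4-methoxybenzyl)oxy]propanoyl}oxazolidin-2-one; 8 (R)-4-methyl-4-(triethylsilyloxy)hept-6-enal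
Product: 14 syn-aldol adduct (S)-4-benzyl-3-[(2S,3R,6R)-3-hydroxy-2-{[(4-methoxybenzyl)oxy]methyl}-6-methyl-6-(triethylsilyloxy)non-8-enoyl]oxazolidin-2-one, via dibutylboron Z-enolate 13 (not isolated)
Conditions: Bu2BOTf, iPr2NEt, CH2Cl2, −78 → 0 °C; then 8, −78 → 0 °C; pH 7 buffer, MeOH, H2O2, 0 °C
Reagents that add atoms: none
Why: Evans syn aldol reaction; the Z-boron enolate reacts through a chair Zimmerman–Traxler transition state on the enolate face away from the benzyl group of the (S)-auxiliary, which forms C3–C4 and sets C4 and C3 in the 2,3-syn sense. With the acyl carbon as C15 and the alkoxymethyl carbon as C5, this is the arrangement in which O3 and C15 end up cis on ring A.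

Step 8
Reactants: 14 syn-aldol adduct
Product: 16 (2S,3R,6R)-2-{[(4-methoxybenzyl)oxy]methyl}-6-methylnon-8-ene-1,3,6-triol, via triethylsilyl-protected diol 15 (not isolated)
Conditions: LiBH4, MeOH, Et2O, 0 °C; then HCl (1% in MeOH), rt
Reagents that add atoms: none
Why: Reductive cleavage of the N-acyl oxazolidinone gives C15 as a primary alcohol and returns the auxiliary; acid methanolysis in the same flask removes the tertiary triethylsilyl ether, which is no longer needed, while the 4-methoxybenzyl ether stays.

Step 9
Reactants: 16 (2S,3R,6R)-2-{[(4-methoxybenzyl)oxy]methyl}-6-methylnon-8-ene-1,3,6-triol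
Product: 18 C3-O-TBS/C15-O-TBDPS ether of triol 16 (C5–OPMB kept; tertiary C10 hydroxyl free), via C15 mono-silyl ether 17 (not isolated)
Conditions: t-BuPh2SiCl (1.05 equiv), imidazole, DMF, 0 °C; then t-BuMe2SiCl, 40 °C
Reagents that add atoms: tert-butyl(chloro)diphenylsilane, CC(C)(C)[Si](Cl)(c1ccccc1)c1ccccc1; tert-butyl(chloro)dimethylsilane, CC(C)(C)[Si](C)(C)Cl
Why: Silyl chlorides with imidazole discriminate by steric access: the primary C15 hydroxyl takes the bulkier group first, the secondary C3 hydroxyl is silylated next, and the tertiary C10 hydroxyl does not react. The diphenylsilyl group is placed on C15 because a primary dimethylsilyl ether would not survive the chromic acid of step 21.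

Step 10
Reactants: 18 C3-O-TBS/C15-O-TBDPS ether
Product: 19 C5 primary alcohol (PMB removed)
Conditions: DDQ, CH2Cl2/pH 7 buffer (10:1), 0 °C → rt
Reagents that add atoms: none
Why: Oxidative cleavage of the 4-methoxybenzyl ether by benzylic hydride abstraction and hydrolysis; silyl ethers, the terminal alkene and the tertiary alcohol are inert to DDQ.

Step 11
Reactants: 19 C5 primary alcohol
Product: 20 C5 aldehyde
Conditions: Dess–Martin periodinane, NaHCO3, CH2Cl2, 0 °C → rt
Reagents that add atoms: none
Why: Dess–Martin oxidation of the only primary alcohol; the neutral conditions keep the C4 stereocentre next to the new aldehyde and the β-silyloxy group intact, and the tertiary alcohol cannot be oxidised.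

Step 12
Reactants: 20 C5 aldehyde
Product: 21 methyl (Z)-enoate (C5=C6 cis; C7 ester)
Conditions: (CF3CH2O)2P(O)CH2CO2Me, KN(SiMe3)2, 18-crown-6, THF, −78 °C; then 20, −78 °C
Reagents that add atoms: methyl bis(2,2,2-trifluoroethyl)phosphonoacetate, COC(=O)CP(=O)(OCC(F)(F)F)OCC(F)(F)F
Why: Still–Gennari variant of the Horner–Wadsworth–Emmons reaction; the electron-poor phosphonate with a dissociated potassium counter-ion eliminates from the kinetic adduct and gives the Z-enoate, and the low temperature avoids epimerisation at C4.

Step 13
Reactants: 21 methyl (Z)-enoate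
Product: 22 (Z)-allylic alcohol (C7–OH)
Conditions: iBu2AlH, CH2Cl2, −78 °C; Rochelle salt (aq)
Reagents that add atoms: none
Why: 1,2-Reduction of the enoate to the allylic alcohol with retention of the Z geometry; one extra equivalent of hydride is consumed by the tertiary hydroxyl.

Step 14
Reactants: 22 (Z)-allylic alcohol
Product: 23 (5S,6R)-cis-epoxy alcohol
Conditions: Ti(OiPr)4, D-(−)-diethyl tartrate, t-BuOOH, 4 Å molecular sieves, CH2Cl2, −20 °C
Reagents that add atoms: tert-butyl hydroperoxide, CC(C)(C)OO
Why: Sharpless asymmetric epoxidation; the D-tartrate complex delivers oxygen to the face of the Z-allylic alcohol that gives the (5S,6R)-cis-epoxide. Allylic 1,3-strain in the Z-alkene (H4 eclipsing the double bond, attack anti to the larger C3 branch) points the same way, so reagent and substrate control should be matched; the isolated terminal alkene is not activated.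

Step 15
Reactants: 23 (5S,6R)-cis-epoxy alcohol
Product: 24 ring A oxepane diol (5R,6R; C6–OH and C7–OH)
Conditions: (+)-10-camphorsulfonic acid (10 mol%), CH2Cl2, 0 °C → rt
Reagents that add atoms: none
Why: Acid-catalysed intramolecular epoxide opening by the tertiary C10 hydroxyl in the 7-exo-tet mode closes ring A and forms the O–C5 bond with inversion, so C5 follows from the epoxide and C6 is retained. Attack at C5 rather than C6 is favoured by the smaller ring and by the inductive deactivation of C6 by the neighbouring hydroxymethyl group.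

Step 16
Reactants: 24 ring A oxepane diol
Product: 26 ring A oxepane carrying the (6R) C6–C7 terminal epoxide on C5, via C7 mono-tosylate 25 (not isolated)
Conditions: NaH, THF, 0 °C; then 1-(p-tolylsulfonyl)imidazole, 0 °C → rt
Reagents that add atoms: none
Why: One-flask primary-selective sulfonylation and intramolecular Williamson displacement by the C6 alkoxide; only the C7–O bond is exchanged, so C6 keeps its configuration.

Step 17
Reactants: 26 terminal epoxide
Product: 27 ring A oxepane with the (6R) vinyl carbinol on C5 and the allyl group on C10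
Conditions: Me3SI, n-BuLi, THF, −10 °C; then 26, −10 °C → rt
Reagents that add atoms: trimethylsulfonium iodide, C[S+](C)C.[I-]
Why: Epoxide-to-allylic-alcohol homologation with dimethylsulfonium methylide; the ylide opens the epoxide at its CH2 terminus and excess ylide deprotonates the sulfonium salt, which eliminates dimethyl sulfide to give the C6 vinyl carbinol without touching C6.

Step 18
Reactants: 27 diene
Product: 28 bicyclic allylic alcohol (rings A and B; C7=C8; C6–OH)
Conditions: second-generation Grubbs catalyst (10 mol%), CH2Cl2 (2 mM), 40 °C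
Reagents that add atoms: none
Why: Ring-closing metathesis of the C6 vinyl and C10 allyl groups forms C7=C8 and closes ring B as the cis-cycloalkene with loss of ethene. The closure spans the trans-2,7-disubstituted oxepane, a strain of the kind that ring-closing metathesis has overcome in inside–outside bicyclo[4.4.1]undecenes of the ingenane class; high dilution suppresses oligomerisation.

Step 19
Reactants: 28 bicyclic allylic alcohol; 29 ethyl vinyl ether
Product: 30 bromoacetal on O6 (2-bromo-1-ethoxyethyl ether; both acetal epimers)
Conditions: N-bromosuccinimide, CH2Cl2, −40 → 0 °C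
Reagents that add atoms: N-bromosuccinimide, O=C1CCC(=O)N1Br
Why: Bromoacetalisation of an enol ether; the bromonium ion of the electron-rich vinyl ether is captured by the C6 hydroxyl, which attaches C12 and C11 to O6, while the far less nucleophilic ring alkene is not brominated.

Step 20
Reactants: 30 bromoacetal; 31 TEMPO
Product: 32 tricyclic lactol ethyl ether with the C8 aminoxy group (O8 trans to C11)
Conditions: Bu6Sn2 (1.5 equiv), hν (sunlamp), PhH (5 mM), 60 °C; 31 (3 equiv) added over 8 h by syringe pump
Reagents that add atoms: none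
Why: Bu3Sn radicals from photolysed Bu6Sn2 abstract bromine from 30; the primary C11 radical, held on O6 by the acetal, adds to C7 of the ring alkene, and the C8 radical so formed couples with the nitroxide 31 to give the C8–O bond. The closest known reaction type is the Ueno–Stork haloacetal cyclisation run with a nitroxide in place of a hydrogen donor (tin-mediated radical cyclisation with TEMPO trapping). Ring C closes in the 5-exo-trig mode; the 6-endo path to C8 is slower for a 2-alkoxy-3-oxahex-5-enyl radical and would give a bridged ring. C7 is set by the tether, since a two-atom link from O6 can reach only the face of C7 that O6 occupies, so the new ring is cis-fused. C8 is set by approach of the bulky nitroxide to the face of the secondary radical remote from the new ring, which places O8 trans to C11, the configuration that step 28 inverts. The step needs cyclisation (about 10^6–10^7 s−1) to outrun capture of the uncyclised radical by 31 (about 10^9 M−1 s−1), which is secured by keeping the stationary nitroxide concentration below about 10^−3 M through slow addition. Hexabutylditin is used in place of a tin hydride so that no hydrogen donor competes with 31 for the C8 radical, and in excess because the nitroxide also scavenges tin radicals and no chain is carried. The acetal carbon needs no control because it becomes the lactone carbonyl.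

Step 21
Reactants: 32 tricyclic lactol ethyl ether
Product: 34 cis-fused γ-lactone with the C8 aminoxy group, via lactol 33 (not isolated)
Conditions: CrO3, H2SO4, H2O, acetone, 0 °C
Reagents that add atoms: water, O
Why: Jones oxidation of a lactol ether: acid hydrolysis of the ethyl acetal and oxidation of the lactol by hexavalent chromium give the γ-lactone; the alkoxyamine is protonated and not oxidised, and the secondary dimethylsilyl and primary diphenylsilyl ethers withstand the brief exposure.

Step 22
Reactants: 34 γ-lactone
Product: 37 α-methylene lactone with the C8 aminoxy group, via Mannich base 35 (not isolated), via trimethylammonium iodide 36 (not isolated)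
Conditions: LiN(iPr)2, THF, −78 °C; [Me2N=CH2]I, −78 °C → rt; then MeI, MeOH, rt; NaHCO3 (aq), CH2Cl2, rt
Reagents that add atoms: N,N-dimethylmethyleneiminium iodide, C[N+](C)=C.[I-]
Why: α-Methylenation of a lactone by enolate Mannich reaction, quaternisation and E1cB elimination installs C13; the C11 enolate has no β-leaving group, and O8 stays masked as the base-stable alkoxyamine so that it can neither translactonise nor add to the new acceptor.

Step 23
Reactants: 37 α-methylene lactone with the C8 aminoxy group
Product: 38 C8 alcohol (O8 trans to C11) of the α-methylene lactone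
Conditions: Zn, AcOH/THF/H2O (3:1:1), 60 °C
Reagents that add atoms: none
Why: Reductive cleavage of the N–O bond of the alkoxyamine by zinc in acetic acid frees the C8 hydroxyl; the unsaturated lactone is not reduced by zinc, and the trans relationship of O8 and C11 disfavours translactonisation.

Step 24
Reactants: 39 (E)-but-2-enal
Product: 41 (Z)-2-bromobut-2-enal, via 2,3-dibromobutanal 40 (not isolated)
Conditions: Br2, CH2Cl2, 0 °C; then Et3N, 0 °C → rt
Reagents that add atoms: bromine, BrBr
Why: Bromination–dehydrobromination of an enal; loss of the acidic α-hydrogen and the β-bromide gives the 2-bromoenal with the formyl group trans to the methyl group, the more stable Z isomer.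

Step 25
Reactants: 41 (Z)-2-bromobut-2-enal
Product: 42 (Z)-2-bromobut-2-en-1-ol
Conditions: NaBH4, CeCl3·7H2O, MeOH, 0 °C
Reagents that add atoms: none
Why: Luche reduction gives clean 1,2-reduction of the enal and leaves the alkene geometry untouched.

Step 26
Reactants: 42 (Z)-2-bromobut-2-en-1-ol
Product: 43 (Z)-[(2-bromobut-2-en-1-yl)oxy](tert-butyl)dimethylsilane
Conditions: t-BuMe2SiCl, imidazole, CH2Cl2, rt
Reagents that add atoms: tert-butyl(chloro)dimethylsilane, CC(C)(C)[Si](C)(C)Cl
Why: Standard silylation of a primary alcohol ahead of the organolithium step.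

Step 27
Reactants: 43 (Z)-[(2-bromobut-2-en-1-yl)oxy](tert-butyl)dimethylsilane
Product: 45 (Z)-2-{[(tert-butyldimethylsilyl)oxy]methyl}but-2-enoic acid, via vinyllithium 44 (not isolated)
Conditions: t-BuLi (2.1 equiv), Et2O, −78 °C; then CO2, −78 °C → rt; citric acid (aq)
Reagents that add atoms: carbon dioxide, O=C=O
Why: Bromine–lithium exchange and carboxylation both proceed with retention at the sp2 carbon, so the carboxyl group takes the place of bromine cis to the methyl group, the geometry of the C8 acyl group of 48.

Step 28
Reactants: 38 C8 alcohol; 45 (Z)-2-{[(tert-butyldimethylsilyl)oxy]methyl}but-2-enoic acid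
Product: 46 C8 ester with inverted C8 (O8 cis to C11); C3–OTBS, C15–OTBDPS, side-chain OTBS
Conditions: PPh3, diisopropyl azodicarboxylate, toluene, 0 °C → rt
Reagents that add atoms: none
Why: Mitsunobu esterification; the carboxylate displaces the C8 oxyphosphonium group by SN2 with inversion, which forms the C8–O ester bond with O8 cis to C11 (8R). Because the acid is never activated at its carbonyl group, the Z-enoate cannot isomerise.

Step 29
Reactants: 46 tris-silyl ether
Product: 47 triol (C3–OH, C15–OH, side-chain CH2OH)
Conditions: HF·pyridine, pyridine, THF, 0 °C → rt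
Reagents that add atoms: none
Why: Buffered fluoride desilylation removes the three silyl ethers without opening the lactone, adding to the methylene lactone or cleaving the C8 ester.

Step 30
Reactants: 47 triol
Product: 48 target CNP0426612.2
Conditions: Ac2O (2.2 equiv), 2,4,6-collidine, CH2Cl2, −20 → 0 °C
Reagents that add atoms: acetic anhydride, CC(=O)OC(C)=O
Why: Chemoselective acetylation with a weak hindered base; the two primary hydroxyls (C15 and the side-chain CH2OH) react much faster than the hindered secondary C3 hydroxyl on ring A, which gives 48.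

## Compound list

1 | (R)-linalool [(3R)-3,7-dimethylocta-1,6-dien-3-ol] | O[C@](C)(CCC=C(C)C)C=C | starting material
2 | (R)-3,7-dimethyl-3-(triethylsilyloxy)octa-1,6-diene | CC[Si](CC)(CC)O[C@](C)(CCC=C(C)C)C=C | intermediate
3 | B-alkyl-9-borabicyclononane adduct of 2 (boron on the former vinyl terminus) | CC[Si](CC)(CC)O[C@](C)(CCC=C(C)C)CCB1C2CCCC1CCC2 | intermediate
4 | (R)-3,7-dimethyl-3-(triethylsilyloxy)oct-6-en-1-ol | CC[Si](CC)(CC)O[C@](C)(CCC=C(C)C)CCO | intermediate
5 | (R)-3,7-dimethyl-3-(triethylsilyloxy)oct-6-enal | CC[Si](CC)(CC)O[C@](C)(CCC=C(C)C)CC=O | intermediate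
6 | (R)-4,8-dimethyl-4-(triethylsilyloxy)nona-1,7-diene | CC[Si](CC)(CC)O[C@](C)(CCC=C(C)C)CC=C | intermediate
7 | secondary ozonide of 6 at the trisubstituted alkene | CC[Si](CC)(CC)O[C@](C)(CCC1OOC(C)(C)O1)CC=C | intermediate
8 | (R)-4-methyl-4-(triethylsilyloxy)hept-6-enal (C3 aldehyde) | CC[Si](CC)(CC)O[C@](C)(CCC=O)CC=C | intermediate
9 | 3-[(4-methoxybenzyl)oxy]propanoic acid | OC(=O)CCOCc1ccc(OC)cc1 | starting material
10 | (S)-4-benzyl-2-oxazolidinone | O=C1N[C@@H](Cc2ccccc2)CO1 | starting material
11 | mixed pivalic anhydride of 9 | COc1ccc(COCCC(=O)OC(=O)C(C)(C)C)cc1 | intermediate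
12 | (S)-4-benzyl-3-{3-[(4-methoxybenzyl)oxy]propanoyl}oxazolidin-2-one | COc1ccc(COCCC(=O)N2[C@@H](Cc3ccccc3)COC2=O)cc1 | intermediate
13 | dibutylboron Z-enolate of 12 | COc1ccc(COC/C=C(\OB(CCCC)CCCC)N2[C@@H](Cc3ccccc3)COC2=O)cc1 | intermediate
14 | syn-aldol adduct (S)-4-benzyl-3-[(2S,3R,6R)-3-hydroxy-2-{[(4-methoxybenzyl)oxy]methyl}-6-methyl-6-(triethylsilyloxy)non-8-enoyl]oxazolidin-2-one | CC[Si](CC)(CC)O[C@](C)(CC[C@@H](O)[C@H](COCc1ccc(OC)cc1)C(=O)N1[C@@H](Cc2ccccc2)COC1=O)CC=C | intermediate
15 | (2S,3R,6R)-2-{[(4-methoxybenzyl)oxy]methyl}-6-methyl-6-(triethylsilyloxy)non-8-ene-1,3-diol | CC[Si](CC)(CC)O[C@](C)(CC[C@@H](O)[C@H](COCc1ccc(OC)cc1)CO)CC=C | intermediate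
16 | (2S,3R,6R)-2-{[(4-methoxybenzyl)oxy]methyl}-6-methylnon-8-ene-1,3,6-triol | O[C@](C)(CC[C@@H](O)[C@H](COCc1ccc(OC)cc1)CO)CC=C | intermediate
17 | C15 tert-butyldiphenylsilyl ether of triol 16 | O[C@](C)(CC[C@@H](O)[C@H](COCc1ccc(OC)cc1)CO[Si](c1ccccc1)(c1ccccc1)C(C)(C)C)CC=C | intermediate
18 | C3-O-TBS/C15-O-TBDPS ether of triol 16 (C5–OPMB; tertiary C10–OH free) | O[C@](C)(CC[C@@H](O[Si](C)(C)C(C)(C)C)[C@H](COCc1ccc(OC)cc1)CO[Si](c1ccccc1)(c1ccccc1)C(C)(C)C)CC=C | intermediate
19 | C5 primary alcohol (PMB removed from 18) | O[C@](C)(CC[C@@H](O[Si](C)(C)C(C)(C)C)[C@H](CO)CO[Si](c1ccccc1)(c1ccccc1)C(C)(C)C)CC=C | intermediate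
20 | C5 aldehyde | O[C@](C)(CC[C@@H](O[Si](C)(C)C(C)(C)C)[C@H](C=O)CO[Si](c1ccccc1)(c1ccccc1)C(C)(C)C)CC=C | intermediate
21 | methyl (Z)-enoate (C5=C6 cis; C7 = CO2Me) | O[C@](C)(CC[C@@H](O[Si](C)(C)C(C)(C)C)[C@H](/C=C\C(=O)OC)CO[Si](c1ccccc1)(c1ccccc1)C(C)(C)C)CC=C | intermediate
22 | (Z)-allylic alcohol (C5=C6 cis; C7–OH) | O[C@](C)(CC[C@@H](O[Si](C)(C)C(C)(C)C)[C@H](/C=C\CO)CO[Si](c1ccccc1)(c1ccccc1)C(C)(C)C)CC=C | intermediate
23 | (5S,6R)-cis-epoxy alcohol (C5–C6 oxirane; C7–OH) | O[C@](C)(CC[C@@H](O[Si](C)(C)C(C)(C)C)[C@H]([C@@H]1O[C@@H]1CO)CO[Si](c1ccccc1)(c1ccccc1)C(C)(C)C)CC=C | intermediate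
24 | ring A oxepane diol (5R,6R; C6–OH, C7–OH; allyl on C10) | OC[C@@H](O)[C@@H]1O[C@](C)(CC[C@@H](O[Si](C)(C)C(C)(C)C)[C@H]1CO[Si](c2ccccc2)(c2ccccc2)C(C)(C)C)CC=C | intermediate
25 | C7 mono-tosylate of 24 | Cc1ccc(S(=O)(=O)OC[C@@H](O)[C@@H]2O[C@](C)(CC[C@@H](O[Si](C)(C)C(C)(C)C)[C@H]2CO[Si](c3ccccc3)(c3ccccc3)C(C)(C)C)CC=C)cc1 | intermediate
26 | ring A oxepane carrying the (6R) C6–C7 terminal epoxide on C5 | C1O[C@H]1[C@@H]2O[C@](C)(CC[C@@H](O[Si](C)(C)C(C)(C)C)[C@H]2CO[Si](c3ccccc3)(c3ccccc3)C(C)(C)C)CC=C | intermediate
27 | ring A oxepane with the (6R) vinyl carbinol on C5 and the allyl group on C10 | C=C[C@@H](O)[C@@H]1O[C@](C)(CC[C@@H](O[Si](C)(C)C(C)(C)C)[C@H]1CO[Si](c2ccccc2)(c2ccccc2)C(C)(C)C)CC=C | intermediate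
28 | bicyclic allylic alcohol (rings A and B; C7=C8; C6–OH) | O[C@H]1[C@@H]2O[C@](C)(CC[C@@H](O[Si](C)(C)C(C)(C)C)[C@H]2CO[Si](c3ccccc3)(c3ccccc3)C(C)(C)C)CC=C1 | intermediate
29 | ethyl vinyl ether | C=COCC | starting material
30 | bromoacetal of 28 on O6 (both acetal epimers) | BrCC(OCC)O[C@H]1[C@@H]2O[C@](C)(CC[C@@H](O[Si](C)(C)C(C)(C)C)[C@H]2CO[Si](c3ccccc3)(c3ccccc3)C(C)(C)C)CC=C1 | intermediate
31 | TEMPO (2,2,6,6-tetramethylpiperidin-1-oxyl) | CC1(C)CCCC(C)(C)N1[O] | starting material
32 | tricyclic lactol ethyl ether with the C8 aminoxy group (O8 trans to C11) | C1C(OCC)O[C@H]2[C@@H]3O[C@](C)(CC[C@@H](O[Si](C)(C)C(C)(C)C)[C@H]3CO[Si](c4ccccc4)(c4ccccc4)C(C)(C)C)C[C@H](ON4C(C)(C)CCCC4(C)C)[C@@H]12 | intermediate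
33 | lactol from 32 | C1C(O)O[C@H]2[C@@H]3O[C@](C)(CC[C@@H](O[Si](C)(C)C(C)(C)C)[C@H]3CO[Si](c4ccccc4)(c4ccccc4)C(C)(C)C)C[C@H](ON4C(C)(C)CCCC4(C)C)[C@@H]12 | intermediate
34 | cis-fused γ-lactone with the C8 aminoxy group | C1C(=O)O[C@H]2[C@@H]3O[C@](C)(CC[C@@H](O[Si](C)(C)C(C)(C)C)[C@H]3CO[Si](c4ccccc4)(c4ccccc4)C(C)(C)C)C[C@H](ON4C(C)(C)CCCC4(C)C)[C@@H]12 | intermediate
35 | C11 (dimethylamino)methyl lactone (Mannich base; C11 epimers) | CN(C)CC1C(=O)O[C@H]2[C@@H]3O[C@](C)(CC[C@@H](O[Si](C)(C)C(C)(C)C)[C@H]3CO[Si](c4ccccc4)(c4ccccc4)C(C)(C)C)C[C@H](ON4C(C)(C)CCCC4(C)C)[C@@H]12 | intermediate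
36 | trimethylammonium iodide of 35 | C[N+](C)(C)CC1C(=O)O[C@H]2[C@@H]3O[C@](C)(CC[C@@H](O[Si](C)(C)C(C)(C)C)[C@H]3CO[Si](c4ccccc4)(c4ccccc4)C(C)(C)C)C[C@H](ON4C(C)(C)CCCC4(C)C)[C@@H]12.[I-] | intermediate
37 | α-methylene lactone with the C8 aminoxy group | C=C1C(=O)O[C@H]2[C@@H]3O[C@](C)(CC[C@@H](O[Si](C)(C)C(C)(C)C)[C@H]3CO[Si](c4ccccc4)(c4ccccc4)C(C)(C)C)C[C@H](ON4C(C)(C)CCCC4(C)C)[C@@H]12 | intermediate
38 | C8 alcohol of the α-methylene lactone (O8 trans to C11) | C=C1C(=O)O[C@H]2[C@@H]3O[C@](C)(CC[C@@H](O[Si](C)(C)C(C)(C)C)[C@H]3CO[Si](c4ccccc4)(c4ccccc4)C(C)(C)C)C[C@H](O)[C@@H]12 | intermediate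
39 | (E)-but-2-enal (crotonaldehyde) | C/C=C/C=O | starting material
40 | 2,3-dibromobutanal | CC(Br)C(Br)C=O | intermediate
41 | (Z)-2-bromobut-2-enal | C/C=C(\Br)C=O | intermediate
42 | (Z)-2-bromobut-2-en-1-ol | C/C=C(\Br)CO | intermediate
43 | (Z)-[(2-bromobut-2-en-1-yl)oxy](tert-butyl)dimethylsilane | C/C=C(\Br)CO[Si](C)(C)C(C)(C)C | intermediate
44 | (Z)-vinyllithium from 43 | C/C=C(\[Li])CO[Si](C)(C)C(C)(C)C | intermediate
45 | (Z)-2-{[(tert-butyldimethylsilyl)oxy]methyl}but-2-enoic acid | C/C=C(\C(=O)O)CO[Si](C)(C)C(C)(C)C | intermediate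
46 | C8 ester (O8 cis to C11) with C3–OTBS, C15–OTBDPS and side-chain OTBS | C=C1C(=O)O[C@H]2[C@@H]3O[C@](C)(CC[C@@H](O[Si](C)(C)C(C)(C)C)[C@H]3CO[Si](c4ccccc4)(c4ccccc4)C(C)(C)C)C[C@@H](OC(=O)/C(=C\C)CO[Si](C)(C)C(C)(C)C)[C@@H]12 | intermediate
47 | triol (C3–OH, C15–OH, side-chain CH2OH) | C=C1C(=O)O[C@H]2[C@@H]3O[C@](C)(CC[C@@H](O)[C@H]3CO)C[C@@H](OC(=O)/C(=C\C)CO)[C@@H]12 | intermediate
48 | CNP0426612.2 (3R,4R,5R,6R,7R,8R,10R) | C=C1C(=O)O[C@H]2[C@@H]3O[C@](C)(CC[C@@H](O)[C@H]3COC(C)=O)C[C@@H](OC(=O)/C(=C\C)COC(C)=O)[C@@H]12 | target

## Step count and least certain steps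

Total step count: 30. Longest linear sequence: 25 steps (steps 1–5, 7–23 and 28–30); steps 6 and 24–27 are side branches.

**Step 20 (key step).** The most likely failure is capture of the uncyclised C11 radical, or of the tin radicals, by the nitroxide before ring closure, combined with slow bromine abstraction from a primary alkyl bromide. The result would be reduced or prematurely oxygenated material and incomplete conversion. Leakage of facial selectivity at C8 would not harm C7 but would lower the usable fraction.
Fallback: a cobalt-mediated two-stage sequence that sets out from 30 and comes back at 32. NaBH4 reduction of ClCo(dmgH)2(py) in MeOH at 0 °C gives the monovalent cobalt nucleophile, which displaces bromide. Visible-light homolysis of the primary alkyl–cobalt bond then lets the C11 radical close onto C7 with no trap present, and recombination with divalent cobalt gives the cyclised secondary alkylcobaloxime F1. Photolysis of F1 in benzene in the presence of 31 then delivers 32, so the nitroxide meets only the cyclised radical.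

**Step 18.** Ring closure may lose to intermolecular metathesis (oligomerisation) or to alkene migration, because the transition state must build the strain of the trans-bridged bicycle.
Fallback: closure of ring B at C6–C7 by a Nozaki–Hiyama–Kishi reaction, setting out from 24 and coming back at 28. Cross metathesis of the allyl group of 24 with pinacol vinylboronate gives the (E)-alkenylboronate F2. ICl followed by NaOMe converts F2 with inversion into the (Z)-vinyl iodide F3. NaIO4 cleaves the C6/C7 diol of F3 to the aldehyde F4. CrCl2 with catalytic NiCl2 in DMSO/THF at high dilution adds the vinylchromium species to the C6 aldehyde, giving 28 together with its C6 epimer F5, which is separated.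

**Step 15.** The seven-membered closure by a tertiary hydroxyl may be too slow, so opening at C6 (8-endo), participation of a silyl ether oxygen, or acid-induced rearrangement of the epoxide could take over.
Fallback: stronger electronic bias toward C5, setting out from 23 and coming back at 24. TEMPO/PhI(OAc)2 in MeCN/water oxidises the C7 alcohol to the glycidic acid F6. Me3SiCHN2 gives the methyl glycidate F7. BF3·OEt2 at −40 °C opens F7 at the β-carbon C5 (the carbon remote from the ester) to the oxepane α-hydroxy ester F8. LiBH4 reduces F8 to 24.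

**Step 28.** Elimination toward C9 or simple lack of reaction may win at the hindered ring alcohol, since the nucleophile is a weakly acidic unsaturated carboxylic acid.
Fallback: inversion by oxidation and reduction, setting out from 38 and coming back at 46. Dess–Martin periodinane gives the C8 ketone F9. NaBH4/CeCl3·7H2O in MeOH at −78 °C should deliver hydride to the face that the nitroxide used, giving the C8 epimer F10 with O8 cis to C11. F10 is esterified with retention by the mixed anhydride of 45 with 2,4,6-trichlorobenzoyl chloride (Et3N, toluene, no nucleophilic amine catalyst, so that the Z-enoate is not isomerised), which gives 46.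

Further compounds

F1 | step 20 | cyclised C8 alkylcobaloxime, (pyridine)bis(dimethylglyoximato)cobalt alkyl of trivalent cobalt (C8 configuration immaterial) | C1C(OCC)O[C@H]2[C@@H]3O[C@](C)(CC[C@@H](O[Si](C)(C)C(C)(C)C)[C@H]3CO[Si](c4ccccc4)(c4ccccc4)C(C)(C)C)CC([Co+2])[C@@H]12.CC(=NO)C(C)=N[O-].CC(=NO)C(C)=N[O-].c1ccncc1
F2 | step 18 | (E)-alkenyl pinacolboronate of diol 24 | OC[C@@H](O)[C@@H]1O[C@](C)(CC[C@@H](O[Si](C)(C)C(C)(C)C)[C@H]1CO[Si](c2ccccc2)(c2ccccc2)C(C)(C)C)C/C=C/B3OC(C)(C)C(C)(C)O3
F3 | step 18 | (Z)-vinyl iodide diol | OC[C@@H](O)[C@@H]1O[C@](C)(CC[C@@H](O[Si](C)(C)C(C)(C)C)[C@H]1CO[Si](c2ccccc2)(c2ccccc2)C(C)(C)C)C/C=C\I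
F4 | step 18 | C6 aldehyde carrying the (Z)-vinyl iodide | O=C[C@@H]1O[C@](C)(CC[C@@H](O[Si](C)(C)C(C)(C)C)[C@H]1CO[Si](c2ccccc2)(c2ccccc2)C(C)(C)C)C/C=C\I
F5 | step 18 | C6 epimer of 28 | O[C@@H]1[C@@H]2O[C@](C)(CC[C@@H](O[Si](C)(C)C(C)(C)C)[C@H]2CO[Si](c3ccccc3)(c3ccccc3)C(C)(C)C)CC=C1
F6 | step 15 | glycidic acid from 23 (C7 carboxylic acid) | O[C@](C)(CC[C@@H](O[Si](C)(C)C(C)(C)C)[C@H]([C@@H]1O[C@@H]1C(=O)O)CO[Si](c1ccccc1)(c1ccccc1)C(C)(C)C)CC=C
F7 | step 15 | methyl glycidate | O[C@](C)(CC[C@@H](O[Si](C)(C)C(C)(C)C)[C@H]([C@@H]1O[C@@H]1C(=O)OC)CO[Si](c1ccccc1)(c1ccccc1)C(C)(C)C)CC=C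
F8 | step 15 | ring A oxepane α-hydroxy methyl ester | COC(=O)[C@@H](O)[C@@H]1O[C@](C)(CC[C@@H](O[Si](C)(C)C(C)(C)C)[C@H]1CO[Si](c2ccccc2)(c2ccccc2)C(C)(C)C)CC=C
F9 | step 28 | C8 ketone of the α-methylene lactone | C=C1C(=O)O[C@H]2[C@@H]3O[C@](C)(CC[C@@H](O[Si](C)(C)C(C)(C)C)[C@H]3CO[Si](c4ccccc4)(c4ccccc4)C(C)(C)C)CC(=O)[C@@H]12
F10 | step 28 | C8 epimer of 38 (O8 cis to C11) | C=C1C(=O)O[C@H]2[C@@H]3O[C@](C)(CC[C@@H](O[Si](C)(C)C(C)(C)C)[C@H]3CO[Si](c4ccccc4)(c4ccccc4)C(C)(C)C)C[C@@H](O)[C@@H]12
A1 | alternative 1 | methyl levulinate | CC(=O)CCC(=O)OC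
A2 | alternative 1 | C5 trimethylsilyl, C6 tert-butyldimethylsilyl ether of the divinyl diol | C=C[C@@H](O[Si](C)(C)C(C)(C)C)[C@@H](C=C)O[Si](C)(C)C
A3 | alternative 1 | allyltrimethylsilane | C=CC[Si](C)(C)C
A4 | alternative 1 | tertiary homoallylic ether | C=C[C@@H](O[Si](C)(C)C(C)(C)C)[C@@H](C=C)O[C@](C)(CCC(=O)OC)CC=C
A5 | alternative 2 | ring A oxepane C6 aldehyde carrying the 2-(bromomethyl)acrylate | O=C[C@@H]1O[C@](C)(CC[C@@H](O[Si](C)(C)C(C)(C)C)[C@H]1COC(C)=O)C[C@@H](OCc2ccc(OC)cc2)/C=C(\CBr)C(=O)OC
A6 | alternative 2 | protected tricyclic α-methylene lactone | C=C1C(=O)O[C@H]2[C@@H]3O[C@](C)(CC[C@@H](O[Si](C)(C)C(C)(C)C)[C@H]3COC(C)=O)C[C@@H](OCc4ccc(OC)cc4)[C@@H]12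
A7 | alternative 3 | 2-furyl oxepane with the C8 aldehyde | O=CC[C@@]1(C)CC[C@@H](O[Si](C)(C)C(C)(C)C)[C@@H](CO[Si](C)(C)C(C)(C)C)[C@@H](O1)c1ccco1
A8 | alternative 3 | oxetane photoadduct | C1=CO[C@]24[C@@H]3O[C@](C)(CC[C@@H](O[Si](C)(C)C(C)(C)C)[C@H]3CO[Si](C)(C)C(C)(C)C)C[C@@H](O4)[C@@H]12
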